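Labels: rings A, C and B form the flavone that carries 4-methoxyphenyl ring B. Rings D, F and E form the second flavone, where E is the central anisole ring (E1 on C2 of ring F, E2 on C8 of ring A, OMe on E4).
Cuts: the O-benzyl groups come off last. Ring C is cut at O1–C2, C3–C4 and C4–C4a (C4a aldehyde plus 4-ethynylanisole). Ring F is cut at O1–C2 and C2–C3 (phloroacetophenone dianion plus an acyl carbon on E1).
Before that, the acyl carbon on E1 and O8a are tied together as a benzo[c]chromen-6-one lactone. This tells O8a apart from O7 and O5 of the otherwise symmetric ring A.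
Enabling feature: E1 and E2 are adjacent ring E carbons that bear C2 of ring F and C8 of ring A. Cutting both bonds at once gives an E1≡E2 aryne, a ring A Grignard reagent and CO2, and a removable chlorine on E6 decides which end takes the nucleophile.
Forward order: A–E biaryl with the carboxyl carbon (step 5), then lactone, dechlorination and benzylation, then ring F (steps 10, 11), then ring C with ring B (steps 12–15), then hydrogenolysis.
Stereochemistry: the target has no stereocentre. The carbinol centre made in step 13 is erased in step 14, and the C8–E2 axis is not controlled.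

Key step: step 5

Assumption: the SMILES gives no sense for the C8–E2 axis, so the compound is made without axial control, as the racemate if the axis is stable.

Step 1
Reactants: 1 phloroglucinol
Product: 2 1,3,5-tris(methoxymethoxy)benzene
Conditions: NaH (3.6 equiv), MOMCl (3.6 equiv), DMF, 0 °C → rt
Reagents that add atoms: chloromethyl methyl ether (MOMCl), COCCl
Why: Williamson-type O-alkylation of the tris-phenoxide with the hard, oxocarbenium-like MOMCl goes to oxygen rather than carbon and installs three acetals that direct lithiation, tolerate Grignard reagents and fall off together in acid.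

Step 2
Reactants: 2 1,3,5-tris(methoxymethoxy)benzene
Product: 4 2,4,6-tris(methoxymethoxy)phenylmagnesium chloride, via aryllithium 3 (not isolated)
Conditions: n-BuLi, THF, 0 °C; MgCl2 (0.5 M in THF), 0 °C → rt; used as the THF solution
Reagents that add atoms: magnesium chloride, [Mg+2].[Cl-].[Cl-]
Why: Directed ortho-metalation between two chelating MOM ethers (the three ring C–H bonds are equivalent, so one aryllithium results) followed by lithium-to-magnesium transmetalation gives a LiCl-solvated aryl Grignard reagent that is nucleophilic enough for an aryne but too mild to attack a sulfonate ester.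

Step 3
Reactants: 5 2-chloro-4-methoxyphenol
Product: 6 2-chloro-6-iodo-4-methoxyphenol
Conditions: NIS (1.05 equiv), p-TsOH (cat.), MeCN, rt, dark
Reagents that add atoms: N-iodosuccinimide, O=C1CCC(=O)N1I
Why: Electrophilic aromatic iodination is steered by the hydroxyl group, the strongest donor, whose para position carries OMe and whose other ortho position carries Cl, so only C6 is open to it.

Step 4
Reactants: 6 2-chloro-6-iodo-4-methoxyphenol
Product: 7 2-chloro-6-iodo-4-methoxyphenyl 4-chlorobenzenesulfonate
Conditions: 4-ClC6H4SO2Cl, Et3N, DMAP (cat.), CH2Cl2, 0 °C → rt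
Reagents that add atoms: 4-chlorobenzenesulfonyl chloride, O=S(=O)(Cl)c1ccc(Cl)cc1
Why: O-Sulfonylation of the acidic 2,6-dihalophenol under nucleophilic catalysis places next to iodine a leaving group that survives iodine–magnesium exchange at −78 °C and departs on gentle warming.

Step 5
Reactants: 7 2-chloro-6-iodo-4-methoxyphenyl 4-chlorobenzenesulfonate, 4 2,4,6-tris(methoxymethoxy)phenylmagnesium chloride, 8 carbon dioxide
Product: 12 2-chloro-4-methoxy-6-[2,4,6-tris(methoxymethoxy)phenyl]benzoic acid, via magnesiated sulfonate 9 (not isolated), via aryne 10 (not isolated), via biaryl Grignard reagent 11 (not isolated)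
Conditions: i-PrMgCl (1.05 equiv), THF, −78 °C; 4 (2.5 equiv), −78 → −10 °C; CO2 (dry gas), −40 °C → rt; cold 0.5 M HCl to pH 3
Reagents that add atoms: carbon dioxide (compound 8), O=C=O
Why: Iodine–magnesium exchange at E2 is complete at −78 °C before anything else happens, and on warming 9 expels the arenesulfonate from E1 to give aryne 10, whose strained triple bond accepts the di-ortho-alkoxy Grignard reagent 4 without a catalyst, so the crowded C8–E2 bond forms through an early transition state. The closest known reaction types are the addition of hindered aryl Grignard reagents to benzynes with electrophilic quench (one-pot biaryl phosphine and m-terphenyl syntheses) and aryne release from 2-magnesiated aryl sulfonates. Regioselectivity is the one selectivity needed: the σ-withdrawing chlorine on E6 opens the internal angle at E2 and stabilises charge on E1, so the nucleophile goes to E2, which is also the less crowded end, while the E4 methoxy group, not adjacent to the triple bond, exerts only a small and opposing inductive bias. Reagent 11 should keep its ortho chlorine below 0 °C, because it is a magnesium and not a lithium carbanion and is further held by a neighbouring MOM oxygen, so CO2 forms the bond from E1 to the future C2 of ring F before a second aryne can arise. No ring closes and no stereocentre forms, and the new axis is not yet stereogenic.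

Step 6
Reactants: 12 2-chloro-4-methoxy-6-[2,4,6-tris(methoxymethoxy)phenyl]benzoic acid
Product: 14 7-chloro-1,3-dihydroxy-9-methoxy-6H-benzo[c]chromen-6-one, via trihydroxy acid 13 (not isolated)
Conditions: 3 M aq HCl, MeOH, 55 °C
Reagents that add atoms: none
Why: Acid-catalysed acetal solvolysis frees three phenols and the carboxyl group then esterifies one of the two equivalent ortho hydroxyls (six-membered lactonisation of a 2'-hydroxybiphenyl-2-carboxylic acid), which marks that oxygen as the future O8a and gives a neutral product that a bicarbonate wash separates from the acid derived from surplus 4.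

Step 7
Reactants: 14 7-chloro-1,3-dihydroxy-9-methoxy-6H-benzo[c]chromen-6-one
Product: 15 1,3-dihydroxy-9-methoxy-6H-benzo[c]chromen-6-one
Conditions: H2 (1 atm), 10% Pd/C, Et3N, THF–EtOH, rt
Reagents that add atoms: none
Why: Catalytic hydrodechlorination over Pd/C with an amine as HCl scavenger removes the spent directing group while no benzyl ether is yet present, and it also uncrowds the lactone carbonyl for step 10.

Step 8
Reactants: 15 1,3-dihydroxy-9-methoxy-6H-benzo[c]chromen-6-one
Product: 16 1,3-bis(benzyloxy)-9-methoxy-6H-benzo[c]chromen-6-one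
Conditions: BnBr (2.5 equiv), K2CO3, DMF, 60 °C
Reagents that add atoms: benzyl bromide, BrCc1ccccc1
Why: Williamson etherification caps O7 and O5 of ring A while the lactone keeps O8a masked, using groups that withstand amide bases, organolithium reagents and mild acid and later leave by hydrogenolysis without touching the two methyl ethers.

Step 9
Reactants: 17 2,4,6-trihydroxyacetophenone
Product: 18 1-[2,4-bis(benzyloxy)-6-hydroxyphenyl]ethanone
Conditions: BnBr (2.1 equiv), K2CO3, DMF, rt → 60 °C
Reagents that add atoms: benzyl bromide, BrCc1ccccc1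
Why: Williamson etherification with two equivalents of halide spares the hydroxyl that is hydrogen-bonded to the acetyl group, a standard selective protection of phloroacetophenone.

Step 10
Reactants: 18 1-[2,4-bis(benzyloxy)-6-hydroxyphenyl]ethanone, 16 1,3-bis(benzyloxy)-9-methoxy-6H-benzo[c]chromen-6-one
Product: 20 1-[2,4-bis(benzyloxy)-6-hydroxyphenyl]-3-{2-[2,4-bis(benzyloxy)-6-hydroxyphenyl]-4-methoxyphenyl}propane-1,3-dione, via dilithium dianion 19 (not isolated)
Conditions: 18 (1.2 equiv), LiN(SiMe3)2 (3.2 equiv per 18), THF, −78 → −10 °C; 16, −78 °C → rt; 1 M HCl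
Reagents that add atoms: none
Why: This is a crossed Claisen condensation, the intermolecular counterpart of the Baker–Venkataraman acyl transfer, in which the enolate carbon of 19 attacks the aryl ester carbonyl, the ring A phenoxide leaves, and the third equivalent of base deprotonates the 1,3-diketone and so drives the opening forward while freeing O8a alone.

Step 11
Reactants: 20 1-[2,4-bis(benzyloxy)-6-hydroxyphenyl]-3-{2-[2,4-bis(benzyloxy)-6-hydroxyphenyl]-4-methoxyphenyl}propane-1,3-dione
Product: 21 5,7-bis(benzyloxy)-2-{2-[2,4-bis(benzyloxy)-6-hydroxyphenyl]-4-methoxyphenyl}-4H-chromen-4-one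
Conditions: Amberlyst 15, i-PrOH–toluene, 80 °C
Reagents that add atoms: none
Why: Acid-catalysed cyclodehydration of an o-hydroxyaryl 1,3-diketone closes ring F by attack of the ring D hydroxyl on the E1-bound carbonyl, and since ketals formed by the ring A phenol at the same carbon stay reversible, the material should drain into the aromatic 4-pyranone.

Step 12
Reactants: 21 5,7-bis(benzyloxy)-2-{2-[2,4-bis(benzyloxy)-6-hydroxyphenyl]-4-methoxyphenyl}-4H-chromen-4-one
Product: 22 4,6-bis(benzyloxy)-3-{2-[5,7-bis(benzyloxy)-4-oxo-4H-chromen-2-yl]-5-methoxyphenyl}-2-hydroxybenzaldehyde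
Conditions: MgCl2, Et3N, (CH2O)n, MeCN–THF, reflux; 1 M HCl
Reagents that add atoms: paraformaldehyde (reacts as formaldehyde), C=O
Why: Casnati–Skattebøl formylation delivers formaldehyde within the magnesium phenoxide complex and therefore only ortho to the single free hydroxyl, where C8 is blocked and C4a is the one open position, so C6 and rings D and E stay untouched.

Step 13
Reactants: 23 4-ethynylanisole, 22 4,6-bis(benzyloxy)-3-{2-[5,7-bis(benzyloxy)-4-oxo-4H-chromen-2-yl]-5-methoxyphenyl}-2-hydroxybenzaldehyde
Product: 25 5,7-bis(benzyloxy)-2-(2-{4,6-bis(benzyloxy)-2-hydroxy-3-[1-hydroxy-3-(4-methoxyphenyl)prop-2-yn-1-yl]phenyl}-4-methoxyphenyl)-4H-chromen-4-one (unselective at the carbinol carbon), via lithium acetylide 24 (not isolated)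
Conditions: 23 (3 equiv), n-BuLi, THF, −78 °C; 22, −78 → −20 °C; aq NH4Cl
Reagents that add atoms: none
Why: 1,2-Addition of an alkynyllithium to the aldehyde (one equivalent is spent on the phenol) is far faster at low temperature than attack on the vinylogous ester carbonyl of ring F, and the new carbinol centre, formed without control, is erased in step 14.

Step 14
Reactants: 25 propargylic alcohol of step 13
Product: 26 5,7-bis(benzyloxy)-2-(2-{4,6-bis(benzyloxy)-2-hydroxy-3-[3-(4-methoxyphenyl)prop-2-ynoyl]phenyl}-4-methoxyphenyl)-4H-chromen-4-one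
Conditions: activated MnO2 (excess), CH2Cl2, rt
Reagents that add atoms: none
Why: MnO2 oxidises the doubly activated benzylic and propargylic alcohol under neutral conditions, which avoids ionisation of this acid-sensitive carbinol and leaves the benzyl ethers alone.

Step 15
Reactants: 26 o-hydroxyaryl ynone of step 14
Product: 27 5,7-bis(benzyloxy)-8-{2-[5,7-bis(benzyloxy)-4-oxo-4H-chromen-2-yl]-5-methoxyphenyl}-2-(4-methoxyphenyl)-4H-chromen-4-one
Conditions: DMAP (20 mol %), DMF, 40 °C
Reagents that add atoms: none
Why: In this nucleophile-catalysed 6-endo-dig oxa-Michael cyclisation DMAP adds to the β-carbon of the ynone and the O8a hydroxyl displaces it by addition–elimination at that same carbon, which leads to the flavone (ring C) and not to the 5-exo aurone.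

Step 16
Reactants: 27 tetrabenzyl ether of the target
Product: 28 8-[2-(5,7-dihydroxy-4-oxo-4H-chromen-2-yl)-5-methoxyphenyl]-5,7-dihydroxy-2-(4-methoxyphenyl)-4H-chromen-4-one (CNP0394081.0)
Conditions: H2 (1 atm), 10% Pd/C, THF–MeOH, rt
Reagents that add atoms: none
Why: Catalytic hydrogenolysis cleaves the four benzylic C–O bonds at ambient pressure, conditions under which aryl methyl ethers and the C2–C3 double bonds of flavones persist.

Compound list
1 | phloroglucinol | Oc1cc(O)cc(O)c1 | starting material
2 | 1,3,5-tris(methoxymethoxy)benzene | COCOc1cc(OCOC)cc(OCOC)c1 | intermediate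
3 | 2,4,6-tris(methoxymethoxy)phenyllithium | COCOc1cc(OCOC)c([Li])c(OCOC)c1 | intermediate
4 | 2,4,6-tris(methoxymethoxy)phenylmagnesium chloride | COCOc1cc(OCOC)c([Mg]Cl)c(OCOC)c1 | intermediate
5 | 2-chloro-4-methoxyphenol | COc1ccc(O)c(Cl)c1 | starting material
6 | 2-chloro-6-iodo-4-methoxyphenol | COc1cc(Cl)c(O)c(I)c1 | intermediate
7 | 2-chloro-6-iodo-4-methoxyphenyl 4-chlorobenzenesulfonate | COc1cc(Cl)c(OS(=O)(=O)c2ccc(Cl)cc2)c(I)c1 | intermediate
8 | carbon dioxide | O=C=O | starting material
9 | [3-chloro-2-(4-chlorobenzenesulfonyloxy)-5-methoxyphenyl]magnesium chloride | COc1cc(Cl)c(OS(=O)(=O)c2ccc(Cl)cc2)c([Mg]Cl)c1 | intermediate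
10 | 3-chloro-5-methoxy-1,2-didehydrobenzene (E1≡E2 aryne) | COC1=CC#CC(Cl)=C1 | intermediate
11 | {2-chloro-4-methoxy-6-[2,4,6-tris(methoxymethoxy)phenyl]phenyl}magnesium chloride | COCOc1cc(OCOC)c(-c2cc(OC)cc(Cl)c2[Mg]Cl)c(OCOC)c1 | intermediate
12 | 2-chloro-4-methoxy-6-[2,4,6-tris(methoxymethoxy)phenyl]benzoic acid | COCOc1cc(OCOC)c(-c2cc(OC)cc(Cl)c2C(=O)O)c(OCOC)c1 | intermediate
13 | 2-chloro-4-methoxy-6-(2,4,6-trihydroxyphenyl)benzoic acid | COc1cc(Cl)c(C(=O)O)c(-c2c(O)cc(O)cc2O)c1 | intermediate
14 | 7-chloro-1,3-dihydroxy-9-methoxy-6H-benzo[c]chromen-6-one | COc1cc(Cl)c2C(=O)Oc3cc(O)cc(O)c3-c2c1 | intermediate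
15 | 1,3-dihydroxy-9-methoxy-6H-benzo[c]chromen-6-one | COc1ccc2C(=O)Oc3cc(O)cc(O)c3-c2c1 | intermediate
16 | 1,3-bis(benzyloxy)-9-methoxy-6H-benzo[c]chromen-6-one | COc1ccc2C(=O)Oc3cc(OCc4ccccc4)cc(OCc4ccccc4)c3-c2c1 | intermediate
17 | 2,4,6-trihydroxyacetophenone | CC(=O)c1c(O)cc(O)cc1O | starting material
18 | 1-[2,4-bis(benzyloxy)-6-hydroxyphenyl]ethanone | CC(=O)c1c(O)cc(OCc2ccccc2)cc1OCc1ccccc1 | intermediate
19 | dilithium phenoxide-enolate of 18 | C=C(O[Li])c1c(O[Li])cc(OCc2ccccc2)cc1OCc1ccccc1 | intermediate
20 | 1-[2,4-bis(benzyloxy)-6-hydroxyphenyl]-3-{2-[2,4-bis(benzyloxy)-6-hydroxyphenyl]-4-methoxyphenyl}propane-1,3-dione | COc1ccc(C(=O)CC(=O)c2c(O)cc(OCc3ccccc3)cc2OCc2ccccc2)c(-c2c(O)cc(OCc3ccccc3)cc2OCc2ccccc2)c1 | intermediate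
21 | 5,7-bis(benzyloxy)-2-{2-[2,4-bis(benzyloxy)-6-hydroxyphenyl]-4-methoxyphenyl}-4H-chromen-4-one | COc1ccc(-c2cc(=O)c3c(OCc4ccccc4)cc(OCc4ccccc4)cc3o2)c(-c2c(O)cc(OCc3ccccc3)cc2OCc2ccccc2)c1 | intermediate
22 | 4,6-bis(benzyloxy)-3-{2-[5,7-bis(benzyloxy)-4-oxo-4H-chromen-2-yl]-5-methoxyphenyl}-2-hydroxybenzaldehyde | COc1ccc(-c2cc(=O)c3c(OCc4ccccc4)cc(OCc4ccccc4)cc3o2)c(-c2c(O)c(C=O)c(OCc3ccccc3)cc2OCc2ccccc2)c1 | intermediate
23 | 4-ethynylanisole | C#Cc1ccc(OC)cc1 | starting material
24 | lithium (4-methoxyphenyl)acetylide | [Li]C#Cc1ccc(OC)cc1 | intermediate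
25 | 5,7-bis(benzyloxy)-2-(2-{4,6-bis(benzyloxy)-2-hydroxy-3-[1-hydroxy-3-(4-methoxyphenyl)prop-2-yn-1-yl]phenyl}-4-methoxyphenyl)-4H-chromen-4-one, both configurations at the carbinol carbon | COc1ccc(C#CC(O)c2c(O)c(-c3cc(OC)ccc3-c3cc(=O)c4c(OCc5ccccc5)cc(OCc5ccccc5)cc4o3)c(OCc3ccccc3)cc2OCc2ccccc2)cc1 | intermediate
26 | 5,7-bis(benzyloxy)-2-(2-{4,6-bis(benzyloxy)-2-hydroxy-3-[3-(4-methoxyphenyl)prop-2-ynoyl]phenyl}-4-methoxyphenyl)-4H-chromen-4-one | COc1ccc(C#CC(=O)c2c(O)c(-c3cc(OC)ccc3-c3cc(=O)c4c(OCc5ccccc5)cc(OCc5ccccc5)cc4o3)c(OCc3ccccc3)cc2OCc2ccccc2)cc1 | intermediate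
27 | 5,7-bis(benzyloxy)-8-{2-[5,7-bis(benzyloxy)-4-oxo-4H-chromen-2-yl]-5-methoxyphenyl}-2-(4-methoxyphenyl)-4H-chromen-4-one | COc1ccc(-c2cc(=O)c3c(OCc4ccccc4)cc(OCc4ccccc4)c(-c4cc(OC)ccc4-c4cc(=O)c5c(OCc6ccccc6)cc(OCc6ccccc6)cc5o4)c3o2)cc1 | intermediate
28 | 8-[2-(5,7-dihydroxy-4-oxo-4H-chromen-2-yl)-5-methoxyphenyl]-5,7-dihydroxy-2-(4-methoxyphenyl)-4H-chromen-4-one | COc1ccc(-c2cc(=O)c3c(O)cc(O)c(-c4cc(OC)ccc4-c4cc(=O)c5c(O)cc(O)cc5o4)c3o2)cc1 | target

Total step count: 16.
Longest linear sequence: 13 steps (5 → 6 → 7 → 12 → 14 → 15 → 16 → 20 → 21 → 22 → 25 → 26 → 27 → 28; the branch from 1 is equally long).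

Steps most likely to fail

Step 5. The hindered reagent 4 may add too slowly, so that aryne 10 is consumed by 9 or by halide. The methoxy group may erode the regioselectivity. Reagent 11 may lose MgCl2 on warming and take up a second aryl group. The fallback replaces aryne chemistry by a Hurtley reaction (copper-catalysed C-arylation). It sets out from 1, which is heated with commercial 2-bromo-4-methoxybenzoic acid (COc1ccc(C(=O)O)c(Br)c1), NaOH and catalytic CuSO4 in water. The phloroglucinolate carbon displaces the bromide that the neighbouring carboxylate activates, giving 4-methoxy-2-(2,4,6-trihydroxyphenyl)benzoic acid F1. F1 lactonises on acidification to 15, where the route is rejoined.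

Step 11. The freed ring A phenol lies as close to the E1-bound carbonyl as the ring D hydroxyl does, so closure to a benzo[c]chromene ketal or to its dehydrated enol ether may compete. The acid may also shift benzyl groups. The fallback masks O8a before the diketone is made.
- It sets out from 16, which is saponified (NaOH, THF–MeOH–H2O) and, after evaporation, doubly allylated (allyl bromide, K2CO3, DMF) to allyl 2-[2-(allyloxy)-4,6-bis(benzyloxy)phenyl]-4-methoxybenzoate F2.
- Claisen condensation of F2 with dianion 19 gives 1-{2-[2-(allyloxy)-4,6-bis(benzyloxy)phenyl]-4-methoxyphenyl}-3-[2,4-bis(benzyloxy)-6-hydroxyphenyl]propane-1,3-dione F3, in which only the ring D hydroxyl can cyclise.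
- Amberlyst 15 then closes ring F to 2-{2-[2-(allyloxy)-4,6-bis(benzyloxy)phenyl]-4-methoxyphenyl}-5,7-bis(benzyloxy)-4H-chromen-4-one F4.
- Pd(PPh3)4 with morpholine removes the allyl group and leads back to 21.

Step 13. The aldehyde, deactivated by its ortho phenoxide, may react sluggishly. The acetylide may attack ring F. The electron-rich o-hydroxy propargylic carbinol may ionise on work-up or on silica. The fallback puts a palladium-catalysed carbonylative annulation in place of steps 12–15. It sets out from 21, which is iodinated with one equivalent of NIS at low temperature at C4a. This is the less crowded of the two open ring A positions and the one ortho to the free hydroxyl. The product is 5,7-bis(benzyloxy)-2-{2-[4,6-bis(benzyloxy)-2-hydroxy-3-iodophenyl]-4-methoxyphenyl}-4H-chromen-4-one F5. PdCl2(PPh3)2, CO (1 atm), Et2NH and alkyne 23 then bring about carbonylative Sonogashira coupling and amine-mediated 6-endo closure in one flask, which gives 27 directly.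

Further compounds
F1 | step 5 | 4-methoxy-2-(2,4,6-trihydroxyphenyl)benzoic acid | COc1ccc(C(=O)O)c(-c2c(O)cc(O)cc2O)c1
F2 | step 11 | allyl 2-[2-(allyloxy)-4,6-bis(benzyloxy)phenyl]-4-methoxybenzoate | COc1ccc(C(=O)OCC=C)c(-c2c(OCC=C)cc(OCc3ccccc3)cc2OCc2ccccc2)c1
F3 | step 11 | 1-{2-[2-(allyloxy)-4,6-bis(benzyloxy)phenyl]-4-methoxyphenyl}-3-[2,4-bis(benzyloxy)-6-hydroxyphenyl]propane-1,3-dione | COc1ccc(C(=O)CC(=O)c2c(O)cc(OCc3ccccc3)cc2OCc2ccccc2)c(-c2c(OCC=C)cc(OCc3ccccc3)cc2OCc2ccccc2)c1
F4 | step 11 | 2-{2-[2-(allyloxy)-4,6-bis(benzyloxy)phenyl]-4-methoxyphenyl}-5,7-bis(benzyloxy)-4H-chromen-4-one | COc1ccc(-c2cc(=O)c3c(OCc4ccccc4)cc(OCc4ccccc4)cc3o2)c(-c2c(OCC=C)cc(OCc3ccccc3)cc2OCc2ccccc2)c1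
F5 | step 13 | 5,7-bis(benzyloxy)-2-{2-[4,6-bis(benzyloxy)-2-hydroxy-3-iodophenyl]-4-methoxyphenyl}-4H-chromen-4-one | COc1ccc(-c2cc(=O)c3c(OCc4ccccc4)cc(OCc4ccccc4)cc3o2)c(-c2c(O)c(I)c(OCc3ccccc3)cc2OCc2ccccc2)c1
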